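Readings and results are calculated from invented constants.

Start with an easy count: whatever leaves the electrophile must turn up somewhere. The electrophile is charged in the smaller amount than the nucleophile, which makes it the limiting reagent, so its balance is the one to write.

| flask | electrophile | nucleophile | buffer base | buffer acid | remark | time |
|---|---|---|---|---|---|---|
| Saturday's | 0.010 M | 1.3 equiv | 3 equiv | 2 equiv | run made earlier |  |
| Tuesday's | 0.015 M | 1.3 equiv | 3 equiv | 2 equiv | run made earlier |  |
| flask | 0.020 M | 1.30 equiv | 3.00 equiv | 2.00 equiv |  | 5.0 min |

| run | time / min | electrophile / % | target / % |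
|---|---|---|---|
| Saturday's | 0.333 | 95 | 2 |
| Saturday's | 1.00 | 83 | 5 |
| Saturday's | 1.50 | 73 | 7 |
| Saturday's | 2.50 | 65 | 14 |
| Saturday's | 4.00 | 52 | 22 |
| Saturday's | 5.00 | 44 | 24 |
| Saturday's | 6.00 | 39 | 25 |
| Tuesday's | 0.333 | 91 | 4 |
| Tuesday's | 1.00 | 73 | 10 |
| Tuesday's | 1.50 | 64 | 14 |
| Tuesday's | 2.50 | 50 | 17 |
| Tuesday's | 4.00 | 40 | 27 |
| Tuesday's | 5.00 | 37 | 28 |
| Tuesday's | 6.00 | 29 | 33 |

(each reading ± 1.5 percentage points)

* part of the electrophile that has reacted at 5.0 min
* pH of the solution at 5.0 min

- the earlier runs do not show the pH; that part of a forecast is a guess

In Tuesday's run at 6.00 min, 29 % of the electrophile remains, so 71.0 % has been used, yet the target reads only 33 %. That gives 0.465 for the target share, meaning target found per electrophile used. Saturday's last reading gives 0.410.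

Two people read this differently. The first holds that each electrophile lost pairs with a nucleophile and ends as target, so the gap is a step still unfinished and the share must climb towards one. The second, whose side I take, holds that the gap is a separate loss, so the share stays near its reading.

Both can use one regularity. Saturday's run at 6.00 min and Tuesday's at 4.00 min have the same starting concentration times time, and at those two moments the electrophile reads 39 % and 40 %.

I take the reciprocal of the fraction left to grow in step with that product. Scaling from Tuesday's last reading, this flask should have 73.1 % reacted, and at the same share 34.0 % target. The runs show no pH, so I offer none.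

The forecast, the first side's number, says 74 % reacted and pH 7, on the ground that “The electrophile decay fits a second-order reaction with nucleophile”.

The flask gives 73.1 % reacted and pH 5.39.

    electrophile + nucleophile → acid + target + leaving group (k = 0.110 M⁻¹ s⁻¹)
    protonated nucleophile ⇌ nucleophile + acid, settled at all times (K = 3.20 × 10⁻⁵ M)
    buffer acid ⇌ buffer base + acid, settled at all times (K = 5.00 × 10⁻⁶ M)
    target + leaving group → side product (k = 0.0410 M⁻¹ s⁻¹)
    2 electrophile → self-condensation product (k = 0.110 M⁻¹ s⁻¹)

The reacted part does not separate the two sides, but the target does. This flask holds 32.6 % target, a share of 0.446, with 39.2 % as self-condensation product, so the first view loses here. It comes nearer in the neighbour charged with 3.20 equiv nucleophile, where the share is 0.662. This flask has not come to rest at 5.0 min. By 50.0 min, 99.7 % of the electrophile has reacted, the target has fallen to 26.4 %, the share stands at 0.265, and the side product has gained 26 percentage points.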